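The cyclopentane is disconnected as a formal (3+2) union of an allyl unit and a ketene. The allyl unit is the C10–C3=C2 triad of a cis-4-methyl-2-carene: C3 becomes the ether-bearing quaternary carbon, C10 its ring CH2 and C2 the ring-fusion CH beside the cyclopropane. An allyl alkynyl ether on C10, unmasked from a dichlorovinyl ether, undergoes a [3,3] shift to an allylketene (C2–C bond) that closes onto the new exocyclic methylene (C10–C bond), fusing a cyclopentenone onto the intact carane in one operation. The temporary ketone then directs the methyl group, the benzylic carbon (o-quinone methide Michael addition) and the aryl ether (oxa-Michael addition), and is removed before double formylation.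

Key step: step 6

Remark: carane numbering is used for the terpene part (C1 and C6 cyclopropane CH, C7 the CMe2 carbon, C10 the carbon on C3); (+)-2-carene (1S,6R) already carries the cyclopropane configuration of the target.

Step 1
Reactants: 1 (+)-2-carene
Product: 2 car-2-en-4-one
Conditions: t-BuOOH, Rh2(C6H10NO)4 (dirhodium tetracaprolactamate, 1 mol%), K2CO3 (cat.), CH2Cl2, 23 °C
Reagents that add atoms: tert-butyl hydroperoxide, CC(C)(C)OO
Why: Rh2-catalysed radical allylic C–H oxidation attacks the only abstractable allylic CH2 (C4) and oxygenates the allyl radical at its terminus remote from the cyclopropane, so no stereocentre is touched.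

Step 2
Reactants: 2 car-2-en-4-one
Product: 3 4-methylenecar-2-ene
Conditions: Ph3PCH3Br, KOt-Bu, THF, 0 → 23 °C
Reagents that add atoms: methyltriphenylphosphonium bromide, C[P+](c1ccccc1)(c1ccccc1)c1ccccc1.[Br-]
Why: Wittig methylenation adds to the enone carbonyl in the 1,2 sense and leaves the vinylcyclopropane intact.

Step 3
Reactants: 3 4-methylenecar-2-ene
Product: 4 cis-4-methylcar-2-ene
Conditions: H2 (1 atm), RhCl(PPh3)3 (5 mol%), benzene–EtOH, 23 °C
Reagents that add atoms: none
Why: Chemoselective homogeneous hydrogenation with RhCl(PPh3)3 should reduce only the 1,1-disubstituted exocyclic alkene and deliver hydrogen to the face opposite the gem-dimethylcyclopropane, so the new C4 methyl is cis to the cyclopropane (4S).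

Step 4
Reactants: 4 cis-4-methylcar-2-ene
Product: 5 allylic alcohol (4-methylcar-2-en-10-ol)
Conditions: SeO2 (0.3 equiv), t-BuOOH, CH2Cl2, 0 → 23 °C
Reagents that add atoms: tert-butyl hydroperoxide, CC(C)(C)OO
Why: SeO2 allylic oxidation (ene reaction followed by [2,3]-sigmatropic shift) occurs on the more substituted alkene carbon and should prefer the CH3 (C10) over the hindered tertiary C4–H, returning the C2=C3 double bond and touching no stereocentre.

Step 5
Reactants: 5 allylic alcohol
Product: 6 (E)-1,2-dichlorovinyl ether
Conditions: KH, Cl2C=CHCl, THF, 0 → 23 °C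
Reagents that add atoms: trichloroethylene, ClC=C(Cl)Cl
Why: O-vinylation of the potassium alkoxide with trichloroethylene (addition to dichloroacetylene generated in situ) is the standard entry to (E)-1,2-dichlorovinyl ethers, the precursors of alkynyl ethers.

Step 6
Reactants: 6 (E)-1,2-dichlorovinyl ether
Product: 9 tricyclic enone, via ethynyl ether 7 (not isolated), via allylketene 8 (not isolated)
Conditions: n-BuLi (2.3 equiv), Et2O, −78 °C; 2,6-di-tert-butyl-4-methylphenol (1.3 equiv), −78 → −20 °C; EtAlCl2 (1.5 equiv), toluene, −78 → 0 °C; aq KNaC4H4O6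
Reagents that add atoms: none
Why: Proposed new method: two equivalents of n-BuLi turn 6 into the lithium alkynyl ether (elimination, then Cl/Li exchange), protonation gives 7, which undergoes the known low-temperature [3,3]-sigmatropic shift of allyl alkynyl ethers to allylketene 8, and EtAlCl2 then lets the new exocyclic methylene attack the ketene carbon, the tertiary cation losing its flanked proton to the Al–Et group so that aqueous work-up of the aluminium dienolate gives the conjugated enone. The closest known reaction types are the [3,3] shift with ketene trapping of allyl and benzyl alkynyl ethers (the benzyl series closes to 2-indanones) and the Lewis-acid acylation of alkenes by ketenes or acylium ions, the new element being the use of the allylketene's own 1,1-disubstituted alkene as the trap. The six-membered chair-like [3,3] array forms the bond from carane C2 to the ketene terminus, and the five-membered ring then closes by 5-endo attack of C10 at the digonal ketene carbon. The single new stereocentre (ring-fusion CH, carane C2) is set in the [3,3] step, the alkyne carbon being delivered suprafacially to the alkene face opposite the gem-dimethylcyclopropane and the cis C4 methyl. The step needs cyclisation rather than ketene dimerisation or (2+2) closure, which intramolecularity and the strain of a bicyclo[2.1.0]pentanone should secure, and proton loss from the CH2 between cation and enolate rather than hydride shift toward the cyclopropane, which the basic Al–Et group and the low temperature favour.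

Step 7
Reactants: 9 tricyclic enone
Product: 10 methyl enone
Conditions: LiN(i-Pr)2, THF, −78 °C; MeI, −78 → −40 °C
Reagents that add atoms: iodomethane, CI
Why: Kinetic deprotonation gives the cross-conjugated α'-enolate, and its alkylation with MeI (enolate alkylation) installs the methyl group, the configuration of this carbon being irrelevant because it is enolised again in step 10.

Step 8
Reactants: 11 2,4,6-trihydroxybenzaldehyde
Product: 12 2,4-bis(benzyloxy)-6-hydroxybenzaldehyde
Conditions: BnBr (2.1 equiv), K2CO3, DMF, 23 °C
Reagents that add atoms: benzyl bromide, BrCc1ccccc1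
Why: Williamson etherification with two equivalents of BnBr takes the para hydroxyl and one ortho hydroxyl, the remaining ortho hydroxyl being deactivated by its hydrogen bond to the formyl group.

Step 9
Reactants: 12 2,4-bis(benzyloxy)-6-hydroxybenzaldehyde
Product: 13 aryl tert-butyl carbonate
Conditions: Boc2O, DMAP (10 mol%), i-Pr2NEt, CH2Cl2, 0 → 23 °C
Reagents that add atoms: di-tert-butyl dicarbonate, CC(C)(C)OC(=O)OC(=O)OC(C)(C)C
Why: DMAP-catalysed O-acylation with Boc2O converts the chelated phenol into the aryl tert-butyl carbonate that later triggers o-quinone methide formation.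

Step 10
Reactants: 10 methyl enone; 13 aryl tert-butyl carbonate
Product: 17 bridged ketone, via carbinol 14 (not isolated), via o-quinone methide 15 (not isolated), via Michael adduct 16 (not isolated)
Conditions: 13, i-BuMgBr, THF, −78 °C; then Li enolate of 10 [LiN(i-Pr)2, THF, −78 °C]; −78 → 23 °C, 12 h; aq NH4Cl
Reagents that add atoms: isobutylmagnesium bromide, CC(C)C[Mg]Br
Why: Grignard addition to the aldehyde, Boc migration and β-elimination release the o-quinone methide, the kinetic α'-enolate of 10 adds to it (Michael addition) on the cyclopentenone face opposite the cyclopropane-bearing ring-fusion substituent with the isobutyl group turned away from the carbocycle (anti to the ring-fusion C–C bond), which should set the quaternary and benzylic stereocentres, and the liberated phenoxide then adds to the enone β-carbon from that same face (oxa-Michael addition), which closes the oxepane and fixes the ether carbon and the cis ring fusion.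

Step 11
Reactants: 17 bridged ketone
Product: 18 alcohol
Conditions: NaBH4, MeOH–THF, 0 → 23 °C
Reagents that add atoms: none
Why: NaBH4 reduction of the hindered cyclopentanone (carbonyl reduction) gives the secondary alcohol as an inconsequential epimer mixture and, being fast and nearly neutral, should forestall retro-oxa-Michael opening of the β-aryloxy ketone.

Step 12
Reactants: 18 alcohol
Product: 19 S-methyl xanthate
Conditions: NaH, CS2, THF, 0 °C; MeI, 23 °C
Reagents that add atoms: carbon disulfide, S=C=S; iodomethane, CI
Why: Xanthate formation (alkoxide, CS2, then S-methylation) prepares the hindered secondary alcohol for radical deoxygenation.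

Step 13
Reactants: 19 S-methyl xanthate
Product: 20 deoxygenated bis(benzyl ether)
Conditions: Bu3SnH, AIBN (cat.), toluene, 110 °C
Reagents that add atoms: none
Why: Barton–McCombie deoxygenation replaces the C–O bond by C–H through a secondary alkyl radical that has no β-leaving group and is not adjacent to the cyclopropane.

Step 14
Reactants: 20 deoxygenated bis(benzyl ether)
Product: 21 resorcinol
Conditions: H2 (1 atm), Pd/C (10% palladium on carbon), EtOAc–EtOH, 23 °C
Reagents that add atoms: none
Why: Hydrogenolysis over Pd/C cleaves both benzyl ethers while the gem-dimethylcyclopropane and the tertiary alkyl aryl ether should survive.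

Step 15
Reactants: 21 resorcinol
Product: 22 CNP0202714.1
Conditions: POCl3 (5 equiv), DMF, 0 → 40 °C; then H2O, NaOAc, 60 °C
Reagents that add atoms: N,N-dimethylformamide, CN(C)C=O; water, O
Why: Vilsmeier–Haack formylation attacks both remaining ring positions, each ortho or para to all three oxygen substituents, and hydrolysis of the bis-iminium salt gives the dialdehyde without touching a stereocentre.

Compound list
1 | (+)-2-carene, (1S,6R)-3,7,7-trimethylbicyclo[4.1.0]hept-2-ene | CC1=C[C@H]2[C@@H](CC1)C2(C)C | starting material
2 | car-2-en-4-one, (1S,6R)-3,7,7-trimethylbicyclo[4.1.0]hept-2-en-4-one | CC1=C[C@H]2[C@@H](CC1=O)C2(C)C | intermediate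
3 | 4-methylenecar-2-ene, (1S,6R)-3,7,7-trimethyl-4-methylidenebicyclo[4.1.0]hept-2-ene | CC1=C[C@H]2[C@@H](CC1=C)C2(C)C | intermediate
4 | cis-4-methylcar-2-ene, (1S,4S,6R)-3,4,7,7-tetramethylbicyclo[4.1.0]hept-2-ene, 4-CH3 cis to the cyclopropane | CC1=C[C@H]2[C@@H](C[C@@H]1C)C2(C)C | intermediate
5 | allylic alcohol, [(1S,4S,6R)-4,7,7-trimethylbicyclo[4.1.0]hept-2-en-3-yl]methanol | OCC1=C[C@H]2[C@@H](C[C@@H]1C)C2(C)C | intermediate
6 | (E)-1,2-dichlorovinyl ether of 5 | Cl/C=C(/Cl)OCC1=C[C@H]2[C@@H](C[C@@H]1C)C2(C)C | intermediate
7 | ethynyl ether of 5 | C#COCC1=C[C@H]2[C@@H](C[C@@H]1C)C2(C)C | intermediate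
8 | allylketene, 2-(4,7,7-trimethyl-3-methylidenebicyclo[4.1.0]hept-2-yl)ethenone, ketene-bearing substituent on C2 trans to the cyclopropane, 4-CH3 cis | O=C=C[C@@H]1C(=C)[C@@H](C)C[C@@H]2[C@H]1C2(C)C | intermediate
9 | tricyclic enone, cyclopentenone fused to the carane C2–C3 bond [C3=CH–C(=O)–CH2–C2H], H on C2 and 4-CH3 both cis to the cyclopropane | O=C1C=C2[C@@H](C)C[C@@H]3[C@H]([C@@H]2C1)C3(C)C | intermediate
10 | methyl enone, 9 with CH(CH3) in place of the CH2 next to the carbonyl (epimers) | O=C1C=C2[C@@H](C)C[C@@H]3[C@H]([C@@H]2C1C)C3(C)C | intermediate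
11 | 2,4,6-trihydroxybenzaldehyde | O=Cc1c(O)cc(O)cc1O | starting material
12 | 2,4-bis(benzyloxy)-6-hydroxybenzaldehyde | O=Cc1c(O)cc(OCc2ccccc2)cc1OCc1ccccc1 | intermediate
13 | 3,5-bis(benzyloxy)-2-formylphenyl tert-butyl carbonate | O=Cc1c(OC(=O)OC(C)(C)C)cc(OCc2ccccc2)cc1OCc1ccccc1 | intermediate
14 | carbinol, 3,5-bis(benzyloxy)-2-(1-hydroxy-3-methylbutyl)phenyl tert-butyl carbonate (racemic) | CC(C)CC(O)c1c(OC(=O)OC(C)(C)C)cc(OCc2ccccc2)cc1OCc1ccccc1 | intermediate
15 | o-quinone methide, 3,5-bis(benzyloxy)-6-(3-methylbutylidene)cyclohexa-2,4-dien-1-one | CC(C)CC=C1C(=O)C=C(OCc2ccccc2)C=C1OCc1ccccc1 | intermediate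
16 | Michael adduct, enone 10 carrying on its now quaternary methyl-bearing carbon the 1-[2,4-bis(benzyloxy)-6-hydroxyphenyl]-3-methylbutyl group, configurations as in the target | CC(C)C[C@@H](c1c(O)cc(OCc2ccccc2)cc1OCc1ccccc1)[C@@]1(C)C(=O)C=C2[C@@H](C)C[C@@H]3[C@H]([C@@H]21)C3(C)C | intermediate
17 | bridged ketone, target skeleton with C=O at the ring CH2 next to the quaternary C(CH3), OBn for both OH and H for both CHO | CC(C)C[C@H]1c2c(OCc3ccccc3)cc(OCc3ccccc3)cc2O[C@]23CC(=O)[C@@]1(C)[C@H]2[C@H]1[C@@H](C[C@@H]3C)C1(C)C | intermediate
18 | alcohol, 17 with CHOH in place of C=O (epimers) | CC(C)C[C@H]1c2c(OCc3ccccc3)cc(OCc3ccccc3)cc2O[C@]23CC(O)[C@@]1(C)[C@H]2[C@H]1[C@@H](C[C@@H]3C)C1(C)C | intermediate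
19 | S-methyl xanthate of 18 | CC(C)C[C@H]1c2c(OCc3ccccc3)cc(OCc3ccccc3)cc2O[C@]23CC(OC(=S)SC)[C@@]1(C)[C@H]2[C@H]1[C@@H](C[C@@H]3C)C1(C)C | intermediate
20 | deoxygenated bis(benzyl ether), target skeleton with OBn for both OH and H for both CHO | CC(C)C[C@H]1c2c(OCc3ccccc3)cc(OCc3ccccc3)cc2O[C@]23CC[C@@]1(C)[C@H]2[C@H]1[C@@H](C[C@@H]3C)C1(C)C | intermediate
21 | resorcinol, target lacking both formyl groups | CC(C)C[C@H]1c2c(O)cc(O)cc2O[C@]23CC[C@@]1(C)[C@H]2[C@H]1[C@@H](C[C@@H]3C)C1(C)C | intermediate
22 | CNP0202714.1 | CC(C)C[C@H]1c2c(O)c(C=O)c(O)c(C=O)c2O[C@]23CC[C@@]1(C)[C@H]2[C@H]1[C@@H](C[C@@H]3C)C1(C)C | target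

Total step count: 15 steps.
Longest linear sequence: 13 steps (steps 1–7, then 10–15).

Steps most likely to fail

Step 6 (proposed new method). The allylketene may dimerise, or the cation formed on ring closure may shift a hydride from the ring-fusion carbon and open the cyclopropane instead of losing the flanked proton. The fallback sets out from 5 and comes back at 10, using known chemistry. Johnson–Claisen rearrangement of 5 with triethyl orthopropionate (cat. EtCO2H, 140 °C) should give the ester ethyl 2-(4,7,7-trimethyl-3-methylidenebicyclo[4.1.0]hept-2-yl)propanoate F1. LiOH hydrolysis gives the acid F2 and SOCl2 the acid chloride F3. SnCl4 (CH2Cl2, −78 °C, then Et3N) closes the cyclopentenone by intramolecular acylation of the exocyclic alkene, giving 10 directly. This fallback makes the two ring bonds in separate operations.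

Step 10. Diastereocontrol at the benzylic carbon may be poor, the o-quinone methide may be quenched by tert-butoxide, or the oxa-Michael closure may remain an unfavourable equilibrium. The fallback sets out from 10 (and 12) and comes back at 17. Enolisation of 10 with LiN(i-Pr)2 and silylation with Me3SiCl gives the trimethylsilyl dienol ether F4. Addition of i-BuMgBr (2.2 equiv) to 12 gives the benzylic alcohol 3,5-bis(benzyloxy)-2-(1-hydroxy-3-methylbutyl)phenol F5. Sc(OTf)3-catalysed dehydration of F5 to o-quinone methide 15 and Mukaiyama–Michael addition of F4 give phenol 16, now isolated so that benzylic epimers can be separated. DBU in toluene then closes 16 to 17.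

Step 4. Over-oxidation to the enal, oxidation at the tertiary allylic C–H or acid-induced opening of the vinylcyclopropane may erode the yield. The fallback sets out from 4 and comes back at 5. Allylic metalation of the C10 methyl with n-BuLi/KOt-Bu and borylation with B(OMe)3 give the dimethyl allylboronate F6, which NaOH/H2O2 oxidises to 5.

Further compounds
F1 | step 6 | ethyl 2-(4,7,7-trimethyl-3-methylidenebicyclo[4.1.0]hept-2-yl)propanoate (configuration of 8, epimers at the propanoate carbon) | CCOC(=O)C(C)[C@@H]1C(=C)[C@@H](C)C[C@@H]2[C@H]1C2(C)C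
F2 | step 6 | 2-(4,7,7-trimethyl-3-methylidenebicyclo[4.1.0]hept-2-yl)propanoic acid | OC(=O)C(C)[C@@H]1C(=C)[C@@H](C)C[C@@H]2[C@H]1C2(C)C
F3 | step 6 | 2-(4,7,7-trimethyl-3-methylidenebicyclo[4.1.0]hept-2-yl)propanoyl chloride | ClC(=O)C(C)[C@@H]1C(=C)[C@@H](C)C[C@@H]2[C@H]1C2(C)C
F4 | step 10 | trimethylsilyl dienol ether of 10 (cross-conjugated, silyloxy diene in the five-membered ring) | C[Si](C)(C)OC1=C(C)[C@H]2[C@H]3[C@@H](C[C@H](C)C2=C1)C3(C)C
F5 | step 10 | 3,5-bis(benzyloxy)-2-(1-hydroxy-3-methylbutyl)phenol (racemic) | CC(C)CC(O)c1c(O)cc(OCc2ccccc2)cc1OCc1ccccc1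
F6 | step 4 | dimethyl [(4,7,7-trimethylbicyclo[4.1.0]hept-2-en-3-yl)methyl]boronate (configuration of 4) | COB(OC)CC1=C[C@H]2[C@@H](C[C@@H]1C)C2(C)C
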